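The route builds the acylfilicinic acid ring (ring A: C-1 carbonyl, C-2 butanoyl-bearing, C-3, C-4 = CMe2, C-5, C-6 bridge-bearing) de novo on the aryl–CH2 bridge, so no statistical CH2O coupling is needed. A 3,4-dihydrocoumarin supplies the arene, the bridge CH2, C-6 and C-5 (lactone carbonyl); the γ-dianion of methyl 4-methyl-3-oxopentanoate supplies C-4 to C-1. In one pot the tertiary carbanion opens the lactone (C-4–C-5) and the ketone enolate then closes ring A by Claisen attack of C-6 on the ester carbon C-1. The step exploits that C-6 lies between two ring carbonyls and that quaternary C-4 leaves a single cyclisation mode. Butanoylation at C-2 finishes the synthesis.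

Key step: step 5

Remark: ring A is an enolised β-triketone; the target and compounds 9 to 11 are written in the tautomeric form of the given structure, which should interconvert freely with the other enol forms.

Step 1
Reactants: 1 2,4,6-trimethoxybenzaldehyde
Product: 2 2,6-dihydroxy-4-methoxybenzaldehyde
Conditions: AlCl3 (5 equiv), CH2Cl2, 0 °C → reflux; 1 M HCl
Reagents that add atoms: none
Why: AlCl3 chelated between the formyl oxygen and an ortho methoxy oxygen should cleave only the two ortho methyl ethers (chelation-controlled Lewis acid demethylation), leaving the para methoxy group.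

Step 2
Reactants: 2 2,6-dihydroxy-4-methoxybenzaldehyde
Product: 4 5-hydroxy-7-methoxy-2H-chromen-2-one, via cinnamate ester 3 (not isolated)
Conditions: Ph3P=CHCO2Et (1.3 equiv), PhNEt2, reflux
Reagents that add atoms: ethyl (triphenylphosphoranylidene)acetate, CCOC(=O)C=P(c1ccccc1)(c1ccccc1)c1ccccc1
Why: Wittig olefination with the stabilised ylide gives the (E)-2-hydroxycinnamate 3, which at the reflux temperature should isomerise and lactonise through either of its two equivalent phenols, the standard one-pot coumarin synthesis from salicylaldehydes.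

Step 3
Reactants: 4 5-hydroxy-7-methoxy-2H-chromen-2-one
Product: 5 5-hydroxy-7-methoxy-3,4-dihydro-2H-chromen-2-one
Conditions: H2 (3 atm), Pd/C (10%), AcOH, 50 °C
Reagents that add atoms: none
Why: Catalytic hydrogenation should saturate the conjugated C3=C4 bond of the coumarin while the arene and the lactone carbonyl remain intact; no stereocentre arises.

Step 4
Reactants: 5 5-hydroxy-7-methoxy-3,4-dihydro-2H-chromen-2-one
Product: 6 6-butanoyl-5-hydroxy-7-methoxy-3,4-dihydro-2H-chromen-2-one
Conditions: butanoic acid (1.5 equiv), BF3·OEt2 (medium), 80 °C; aq. NaOAc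
Reagents that add atoms: butanoic acid, CCCC(=O)O
Why: Friedel–Crafts acylation (O-acylation and Fries-type migration under BF3) should place the butanoyl group ortho to the free phenol as a BF2 chelate; because the arene becomes a symmetric 2-alkyl-5-methoxyresorcinol core once the lactone is opened, acylation at C-8 instead would lead to the same compound 8, so site selectivity is not critical.

Step 5
Reactants: 6 6-butanoyl-5-hydroxy-7-methoxy-3,4-dihydro-2H-chromen-2-one; 7 methyl 4-methyl-3-oxopentanoate
Product: 9 2-[(3-butanoyl-2,6-dihydroxy-4-methoxyphenyl)methyl]-3,5-dihydroxy-4,4-dimethylcyclohexa-2,5-dien-1-one, via acyclic diketo ester 8 (not isolated)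
Conditions: 7 (2.5 equiv), LiN(iPr)2 (5 equiv), THF, −78 → 0 °C; add 6 as its lithium phenoxide (1 equiv LiN(iPr)2, THF), −78 → 0 °C; then t-BuOH, KOtBu (4 equiv), 60 °C; 1 M HCl, 0 °C
Reagents that add atoms: none
Why: The γ-carbanion of the β-keto ester dianion (acylation of 1,3-dicarbonyl dianions by esters, here an aryl lactone acting as an active ester) should add to the lactone carbonyl and expel the phenoxide, giving diketo ester 8 as its polyanion; alkoxide then equilibrates the enolates, and the C-6 enolate of the C-5 ketone attacks the ester carbon C-1 with loss of methoxide (Claisen/Dieckmann condensation, the reaction type behind dimedone, syncarpic acid and acylphloroglucinol syntheses). Ring A closes in a 6-(enolendo)-exo-trig mode, which is favoured for enolates. No stereocentre is formed. The step needs C- over O-acylation and attack at the lactone rather than at the aryl ketone: the aryl ketone is flanked by two ortho oxygens and conjugated to a phenoxide, and any enol lactone from O-attack should be funnelled by alkoxide to the C-acyl product, which leaves the equilibrium as its delocalised trione enolate. Quaternary C-4 prevents enolisation between C-3 and C-5 and leaves only four-membered aldol alternatives, so C-6 is the sole carbon nucleophile that can reach C-1. The gem-dimethyl group should also favour closure (Thorpe–Ingold effect).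

Step 6
Reactants: 9 2-[(3-butanoyl-2,6-dihydroxy-4-methoxyphenyl)methyl]-3,5-dihydroxy-4,4-dimethylcyclohexa-2,5-dien-1-one
Product: 11 2-butanoyl-6-[(3-butanoyl-2,6-dihydroxy-4-methoxyphenyl)methyl]-3,5-dihydroxy-4,4-dimethylcyclohexa-2,5-dien-1-one, via enol butanoate 10 (not isolated)
Conditions: butanoic acid (1.05 equiv), DCC (1.1 equiv), DMAP (1.2 equiv), CH2Cl2, 0 °C → rt
Reagents that add atoms: butanoic acid, CCCC(=O)O
Why: Steglich-type O-acylation of the strongly acidic trione enol, ion-paired with protonated DMAP, followed by DMAP-mediated O-to-C acyl migration to C-2, the only unsubstituted ring carbon, is the established route from cyclic 1,3-diones to 2-acyl derivatives and should outpace esterification of the neutral, hydrogen-bonded phenols.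

Compound list
1 | 2,4,6-trimethoxybenzaldehyde | COc1cc(OC)c(C=O)c(OC)c1 | starting material
2 | 2,6-dihydroxy-4-methoxybenzaldehyde | COc1cc(O)c(C=O)c(O)c1 | intermediate
3 | ethyl (E)-3-(2,6-dihydroxy-4-methoxyphenyl)prop-2-enoate (cinnamate ester) | CCOC(=O)/C=C/c1c(O)cc(OC)cc1O | intermediate
4 | 5-hydroxy-7-methoxy-2H-chromen-2-one | COc1cc(O)c2ccc(=O)oc2c1 | intermediate
5 | 5-hydroxy-7-methoxy-3,4-dihydro-2H-chromen-2-one | COc1cc(O)c2CCC(=O)Oc2c1 | intermediate
6 | 6-butanoyl-5-hydroxy-7-methoxy-3,4-dihydro-2H-chromen-2-one | CCCC(=O)c1c(OC)cc2OC(=O)CCc2c1O | intermediate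
7 | methyl 4-methyl-3-oxopentanoate | COC(=O)CC(=O)C(C)C | starting material
8 | methyl 7-(3-butanoyl-2,6-dihydroxy-4-methoxyphenyl)-4,4-dimethyl-3,5-dioxoheptanoate (acyclic diketo ester) | COC(=O)CC(=O)C(C)(C)C(=O)CCc1c(O)cc(OC)c(C(=O)CCC)c1O | intermediate
9 | 2-[(3-butanoyl-2,6-dihydroxy-4-methoxyphenyl)methyl]-3,5-dihydroxy-4,4-dimethylcyclohexa-2,5-dien-1-one | CCCC(=O)c1c(OC)cc(O)c(CC2=C(O)C(C)(C)C(O)=CC2=O)c1O | intermediate
10 | 4-[(3-butanoyl-2,6-dihydroxy-4-methoxyphenyl)methyl]-5-hydroxy-6,6-dimethyl-3-oxocyclohexa-1,4-dien-1-yl butanoate (enol butanoate) | CCCC(=O)OC1=CC(=O)C(Cc2c(O)cc(OC)c(C(=O)CCC)c2O)=C(O)C1(C)C | intermediate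
11 | 2-butanoyl-6-[(3-butanoyl-2,6-dihydroxy-4-methoxyphenyl)methyl]-3,5-dihydroxy-4,4-dimethylcyclohexa-2,5-dien-1-one | CCCC(=O)C1=C(O)C(C)(C)C(O)=C(Cc2c(O)cc(OC)c(C(=O)CCC)c2O)C1=O | target

Total step count: 6. Longest linear sequence: 6 steps (1 → 11).

Steps most likely to fail

Step 5. The hindered tertiary carbanion may take a proton from the lactone α-CH2 instead of adding to the carbonyl; the ring would then open to a ketene and the less hindered α-carbon of the β-keto ester would be acylated. Alkoxide may also cleave the C-4–C-5 bond by retro-Claisen reaction, and prolonged heating in base may break the methylene bridge of the product. The fallback sets out from 6 and comes back at 8. The lithium enolate of benzyl 2-methylpropanoate (LiN(iPr)2, THF, −78 °C) opens the lactone in a crossed Claisen condensation to benzyl 5-(3-butanoyl-2,6-dihydroxy-4-methoxyphenyl)-2,2-dimethyl-3-oxopentanoate F1. Hydrogenolysis (H2, Pd/C, EtOAc) gives 5-(3-butanoyl-2,6-dihydroxy-4-methoxyphenyl)-2,2-dimethyl-3-oxopentanoic acid F2. Activation with excess carbonyldiimidazole and decarboxylative chain extension with Mg(O2CCH2CO2Me)2 (phenols carbonylated in passing are released in the acidic work-up) gives 8, which is then cyclised in a separate operation (NaH, THF, reflux) to 9.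

Step 6. Esterification of the phenols may compete with acylation of the trione, or the acyl transfer may stop at the enol ester stage. The fallback sets out from 9 and comes back at 11. Exhaustive acylation with butanoic anhydride (4 equiv), Et3N and DMAP in CH2Cl2 should C-acylate ring A by the same O-to-C migration and esterify both phenols, giving 4-butanoyl-2-[(5-butanoyl-2,4-dihydroxy-3,3-dimethyl-6-oxocyclohexa-1,4-dien-1-yl)methyl]-5-methoxy-1,3-phenylene dibutanoate F3. Mild methanolysis (K2CO3, MeOH, 0 °C) then removes only the aryl esters, since the C-acyl triketone is protected as its enolate, and gives 11.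

Step 1. Ether cleavage may stop after the first ortho group or extend to the para methoxy group. The fallback sets out from 1 and comes back at 2. Exhaustive demethylation (BBr3, CH2Cl2, −78 °C → rt) gives 2,4,6-trihydroxybenzaldehyde F4. One equivalent of Me2SO4 with K2CO3 in acetone should then methylate the para hydroxyl, the most acidic one and the only one not hydrogen-bonded to the formyl group, to give 2.

Further compounds
F1 | step 5 | benzyl 5-(3-butanoyl-2,6-dihydroxy-4-methoxyphenyl)-2,2-dimethyl-3-oxopentanoate | CCCC(=O)c1c(OC)cc(O)c(CCC(=O)C(C)(C)C(=O)OCc2ccccc2)c1O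
F2 | step 5 | 5-(3-butanoyl-2,6-dihydroxy-4-methoxyphenyl)-2,2-dimethyl-3-oxopentanoic acid | CCCC(=O)c1c(OC)cc(O)c(CCC(=O)C(C)(C)C(=O)O)c1O
F3 | step 6 | 4-butanoyl-2-[(5-butanoyl-2,4-dihydroxy-3,3-dimethyl-6-oxocyclohexa-1,4-dien-1-yl)methyl]-5-methoxy-1,3-phenylene dibutanoate | CCCC(=O)C1=C(O)C(C)(C)C(O)=C(Cc2c(OC(=O)CCC)cc(OC)c(C(=O)CCC)c2OC(=O)CCC)C1=O
F4 | step 1 | 2,4,6-trihydroxybenzaldehyde | O=Cc1c(O)cc(O)cc1O
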